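**Leftover asked.** What I wanted from Tuesday's flask was its leftover: how much substrate stood unreacted after 10 h, and the same for Thursday's and Monday's, which differ from it in time.

| flask | substrate | reagent | initiator | time |
|---|---|---|---|---|
| Tuesday's | 1.0 M | 0.800 M | 25 mM | 10 h |
| Thursday's | 1.0 M | 0.800 M | 25 mM | 8.0 h |
| Monday's | 1.0 M | 0.800 M | 25 mM | 15 h |

    substrate + initiating radical → capped initiator + first chain carrier (k1 = 17000 M⁻¹ s⁻¹)
    initiator → 2 initiating radical (k2 = 0.048 h⁻¹)
    2 second chain carrier → ended chains B (k3 = 9.6 × 10⁸ M⁻¹ s⁻¹)
    reagent + first chain carrier ⇌ product + second chain carrier (K4 = 0.22, k4 = 4.0 × 10⁶ M⁻¹ h⁻¹)
    substrate + second chain carrier → released group + first chain carrier (k5 = 2.7 × 10⁶ M⁻¹ h⁻¹)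
    2 first chain carrier → ended chains A (k6 = 6 × 10⁶ M⁻¹ s⁻¹)

- a species is counted by the substrate in it: one ended chains A counts as two
- a doubled species enters its step squared and goes two at a time
- run time (Tuesday's): 10 h

- which of these there is most of at the end, counted by the substrate in it, Tuesday's (first chain carrier / product / substrate)
- which of these there is most of at the end, counted by the substrate in it, Thursday's (first chain carrier / product / substrate)
- which of these there is most of at the end, counted by the substrate in it, Monday's (first chain carrier / product / substrate)
- how much there is at the end of the one of these that leads, in percent of the substrate charged: Tuesday's
- how much there is at the end of the one of these that leads, in percent of the substrate charged: Thursday's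
- how much there is at the end of the one of these that leads, in percent of the substrate charged: Monday's

**Start rate.** I reckoned the rate and left the concentrations aside. Initiator makes radicals, each radical caps on a substrate and starts a first chain carrier, and the first carrier's self-ending constant is far smaller than the second's. So I balanced radical making against self-ending of the second carrier. That carrier takes substrate at 0.0503 M h⁻¹, and with the first carrier in steady state I took product to form at about that net rate.

**What slows.** The carrier level follows the root of the initiator, which costs a factor 0.787 by the end of Tuesday's. Substrate also slows its own use, since the fall is pseudo-first-order, so I went to logarithms. The logarithm of the substrate falls along a curve that flattens with the initiator, and its whole fall on this reckoning, twice the start rate per molar of substrate over the initiator's decay constant, I call the reach 2.10. The part of the reach used by any time is the reach times one minus the initiator factor. That leaves 63.9% on Tuesday's, 69.3% on Thursday's and 53.1% on Monday's.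

**Third factor.** By my reckoning the back step from product and the fall of the reagent lift the first carrier to 4.71 times the second by the end of Tuesday's, and its self-ending then costs 0.937. Together the three factors leave Tuesday's rate at half its start. That third factor pushes my leftover up, capping, reckoned at 0.0191 M of substrate on Tuesday's, pushes it down, and I let the figures stand. On this reckoning Monday's keeps more than the 46.9% that has left it, so substrate leads there, and Tuesday's and Thursday's keep more.

**The forecast.** It named substrate on Tuesday's at 63.2%, substrate on Thursday's at 68.6% and substrate on Monday's at 52.6%, each lower than mine, holding that “unconsumed substrate still leads”.

**The flasks.** Substrate led, at 63.1% on Tuesday's, 68.5% on Thursday's and 52.8% on Monday's. Tuesday's held 36.8% as product with 62% of its initiator unspent, and its logarithmic fall read 0.460 against the reach 2.10. Put on Thursday's flask read at 30 h, the reach gives 34.1%. That flask stood higher, at 37.2% substrate, with product ahead at 62.0%.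

The constants are invented; no experiment stands behind them.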